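**Plan**

Thelephenol is an achiral diarylmethane. Ring A is the phenol ring that carries CH2OH and one bromine; ring B is the 3,5-dibromo-4-hydroxyphenyl ring.
Retrosynthesis: functional-group changes (ArCH2OH from CO2Me, the ring A C–Br bond, both ArO–Me bonds) lead back to a dimethoxy diarylmethane ester. Ring B of that ester is then cut at C1'–C2' and C1'–C6'.
Enabling feature: ring B is symmetric about the axis through C4'(–O) and C1'. Atoms C2'–C6', the oxygen and both bromines therefore map onto a 3,5-dibromo-4-methoxypyrylium cation, and C1', the only ring B carbon bearing the bridging CH2, is supplied as a phosphorus ylide carbon.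
Forward: ring A is bought as an aldehyde ester and its side chain is extended to a 2-arylethylphosphonium salt (steps 1–4). The pyrylium salt is made from 4H-pyran-4-one (steps 5–6). Ring B is built in step 7 by exchange of the pyrylium oxygen for the ylide carbon, followed by demethylation, bromination of ring A and ester reduction (steps 8–10).
Stereochemistry: the target has no stereocentre and no stereogenic double bond, so only regiochemistry needs control.

Key step: step 7

Assumption: the pyrylium salt is moisture-sensitive, so it is taken to be collected by precipitation under argon and used at once; the NaBr formed with the ylide is taken to stay undissolved in cold THF.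

**Route**

Step 1
Reactants: 1 methyl 3-formyl-4-methoxybenzoate
Product: 2 methyl 3-ethenyl-4-methoxybenzoate
Conditions: Ph3PCH3Br, KOtBu, THF, 0 °C to rt
Reagents that add atoms: methyltriphenylphosphonium bromide, C[P+](c1ccccc1)(c1ccccc1)c1ccccc1.[Br-]
Why: Wittig methylenation; the unstabilised ylide should react with the aldehyde far faster than with the methyl ester, and the carbon it delivers later becomes C1' of ring B.

Step 2
Reactants: 2 methyl 3-ethenyl-4-methoxybenzoate
Product: 4 methyl 3-(2-hydroxyethyl)-4-methoxybenzoate, via B-alkyl-9-BBN adduct 3 (not isolated)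
Conditions: 9-BBN (9-borabicyclo[3.3.1]nonane), THF, 0 °C to rt; then 30% H2O2, aq NaOAc, 0 °C to rt
Reagents that add atoms: 9-borabicyclo[3.3.1]nonane, B1C2CCCC1CCC2; hydrogen peroxide, OO
Why: Hydroboration–oxidation; 9-BBN places boron on the terminal carbon of styrenes with high anti-Markovnikov selectivity and leaves the benzoate alone, and the acetate-buffered peroxide oxidation should avoid saponification.

Step 3
Reactants: 4 methyl 3-(2-hydroxyethyl)-4-methoxybenzoate
Product: 5 methyl 3-(2-bromoethyl)-4-methoxybenzoate
Conditions: CBr4, PPh3 (6), CH2Cl2, 0 °C to rt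
Reagents that add atoms: carbon tetrabromide, BrC(Br)(Br)Br
Why: Appel reaction; a primary alcohol is converted into the bromide under neutral conditions at low temperature, which the ester and the aryl ether tolerate.

Step 4
Reactants: 5 methyl 3-(2-bromoethyl)-4-methoxybenzoate; 6 triphenylphosphine
Product: 7 {2-[2-methoxy-5-(methoxycarbonyl)phenyl]ethyl}triphenylphosphonium bromide
Conditions: MeCN, reflux; Et2O (precipitation)
Reagents that add atoms: none
Why: SN2 quaternisation of triphenylphosphine by a primary alkyl bromide; the para ester lowers the nucleophilicity of the methoxy oxygen, so ring closure to a dihydrobenzofuran should not compete.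

Step 5
Reactants: 8 4H-pyran-4-one
Product: 9 3,5-dibromo-4H-pyran-4-one
Conditions: Br2, pyridine, CH2Cl2, 0 °C to rt
Reagents that add atoms: bromine, BrBr
Why: Alpha-bromination of a vinylogous ester by addition–dehydrobromination; C3 and C5 are the nucleophilic carbons of the two enol-ether double bonds and pyridine takes up the HBr.

Step 6
Reactants: 9 3,5-dibromo-4H-pyran-4-one
Product: 10 3,5-dibromo-4-methoxypyrylium tetrafluoroborate
Conditions: Me3OBF4, CH2Cl2, rt, argon; Et2O (precipitation)
Reagents that add atoms: trimethyloxonium tetrafluoroborate, C[O+](C)C.F[B-](F)(F)F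
Why: O-alkylation of a 4-pyranone carbonyl oxygen with a trialkyloxonium salt, the usual entry to 4-alkoxypyrylium salts; the gain in aromaticity should offset the lower basicity caused by the two bromines.

Step 7
Reactants: 7 {2-[2-methoxy-5-(methoxycarbonyl)phenyl]ethyl}triphenylphosphonium bromide; 10 3,5-dibromo-4-methoxypyrylium tetrafluoroborate
Product: 14 methyl 3-(3,5-dibromo-4-methoxybenzyl)-4-methoxybenzoate, via ylide 11 (not isolated), via 2H-pyran adduct 12 (not isolated), via dienal phosphonium salt 13 (not isolated)
Conditions: 7, NaN(SiMe3)2 (1.0 equiv), THF, −78 to 0 °C; clear ylide solution added to 10 (1.2 equiv) in CH2Cl2/THF, −78 °C; then NaN(SiMe3)2 (1.0 equiv), −78 to 40 °C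
Reagents that add atoms: none
Why: Proposed new method: the unstabilised ylide 11 should add to the unhindered, equivalent C2/C6 positions of cation 10 to give 2H-pyran 12, which opens by oxa-6π electrocyclic ring opening to dienal 13 with the phosphonium group at the far end of the chain; the second equivalent of base then forms a delocalised ylide whose carbon attacks the aldehyde, and loss of Ph3PO from the oxaphosphetane gives ring B at the benzene oxidation level, the new bonds being C1'–C2' (ylide addition) and C1'–C6' (olefination). The closest known reaction type is the conversion of 2,4,6-trisubstituted pyrylium salts into benzenes by alkylidenetriphenylphosphoranes, supported by the known C2 addition and ring opening of alpha-unsubstituted pyrylium salts with carbon nucleophiles to 2Z-dienals; the combination has not been shown for a 3,5-dihalo-4-alkoxypyrylium salt without alpha substituents. Ring B, the only ring formed, is closed as a six-membered carbocycle by intramolecular Wittig olefination (6-exo-trig attack of the ylide carbon on the aldehyde, equally describable as 6π closure of the phosphonio-trienolate). No stereocentre is created; the ring-derived C=C of 13 is Z by origin, and the other C=C can reach the geometry needed for closure through the reversible 2H-pyran/dienal valence tautomerism and the low rotation barrier of the delocalised ylide. The step needs attack at C2/C6 and not at C4 (displacement of methoxide) or at the O-methyl carbon, and the two bromines flanking C4 together with the donor methoxy group on C4 should secure this. Inverse addition at −78 °C with NaBr left behind should keep a second ylide from intercepting the aldehyde of 13 and bromide from demethylating 10.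

Step 8
Reactants: 14 methyl 3-(3,5-dibromo-4-methoxybenzyl)-4-methoxybenzoate
Product: 15 methyl 3-(3,5-dibromo-4-hydroxybenzyl)-4-hydroxybenzoate
Conditions: BBr3, CH2Cl2, −78 to 0 °C; H2O
Reagents that add atoms: none
Why: Lewis-acid cleavage of aryl methyl ethers (O–B complexation, then SN2 attack of bromide on the methyl group); the twisted, hindered ring B ether and the ring A ether should both cleave, while the methyl ester and the aryl bromides persist at or below 0 °C.

Step 9
Reactants: 15 methyl 3-(3,5-dibromo-4-hydroxybenzyl)-4-hydroxybenzoate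
Product: 16 methyl 3-bromo-5-(3,5-dibromo-4-hydroxybenzyl)-4-hydroxybenzoate
Conditions: Br2 (1.0 equiv), AcOH, rt
Reagents that add atoms: bromine, BrBr
Why: Electrophilic aromatic bromination of a phenol; ring A has exactly one free position ortho to its hydroxyl (para is blocked by the ester), whereas every ortho and para position of the ring B phenol is already substituted.

Step 10
Reactants: 16 methyl 3-bromo-5-(3,5-dibromo-4-hydroxybenzyl)-4-hydroxybenzoate
Product: 17 thelephenol, 2,6-dibromo-4-{[3-bromo-2-hydroxy-5-(hydroxymethyl)phenyl]methyl}phenol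
Conditions: iBu2AlH (excess), THF, −78 to 0 °C; aq KNaC4H4O6
Reagents that add atoms: none
Why: Hydride reduction of a benzoate ester to the benzylic alcohol; excess iBu2AlH covers the two phenolic protons, aryl bromides are inert to it, and the near-neutral tartrate work-up should spare the acid-sensitive 4-hydroxybenzyl alcohol.

**Compound list**

1 | methyl 3-formyl-4-methoxybenzoate | COC(=O)c1ccc(OC)c(C=O)c1 | starting material
2 | methyl 3-ethenyl-4-methoxybenzoate | COC(=O)c1ccc(OC)c(C=C)c1 | intermediate
3 | methyl 3-[2-(9-borabicyclo[3.3.1]nonan-9-yl)ethyl]-4-methoxybenzoate (not isolated) | COC(=O)c1ccc(OC)c(CCB2C3CCCC2CCC3)c1 | intermediate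
4 | methyl 3-(2-hydroxyethyl)-4-methoxybenzoate | COC(=O)c1ccc(OC)c(CCO)c1 | intermediate
5 | methyl 3-(2-bromoethyl)-4-methoxybenzoate | COC(=O)c1ccc(OC)c(CCBr)c1 | intermediate
6 | triphenylphosphine | c1ccc(cc1)P(c1ccccc1)c1ccccc1 | starting material
7 | {2-[2-methoxy-5-(methoxycarbonyl)phenyl]ethyl}triphenylphosphonium bromide | COC(=O)c1ccc(OC)c(CC[P+](c2ccccc2)(c2ccccc2)c2ccccc2)c1.[Br-] | intermediate
8 | 4H-pyran-4-one | O=c1ccocc1 | starting material
9 | 3,5-dibromo-4H-pyran-4-one | O=c1c(Br)cocc1Br | intermediate
10 | 3,5-dibromo-4-methoxypyrylium tetrafluoroborate | COc1c(Br)c[o+]cc1Br.F[B-](F)(F)F | intermediate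
11 | methyl 4-methoxy-3-[2-(triphenyl-λ5-phosphanylidene)ethyl]benzoate (ylide, not isolated) | COC(=O)c1ccc(OC)c(CC=P(c2ccccc2)(c2ccccc2)c2ccccc2)c1 | intermediate
12 | {1-(3,5-dibromo-4-methoxy-2H-pyran-2-yl)-2-[2-methoxy-5-(methoxycarbonyl)phenyl]ethyl}triphenylphosphonium tetrafluoroborate (racemic mixture of diastereomers, not isolated) | COC(=O)c1ccc(OC)c(CC(C2OC=C(Br)C(OC)=C2Br)[P+](c2ccccc2)(c2ccccc2)c2ccccc2)c1.F[B-](F)(F)F | intermediate
13 | {(3E,5Z)-4,6-dibromo-5-methoxy-1-[2-methoxy-5-(methoxycarbonyl)phenyl]-7-oxohepta-3,5-dien-2-yl}triphenylphosphonium tetrafluoroborate (racemic; the geometric isomer able to cyclise, not isolated) | COC(=O)c1ccc(OC)c(CC(/C=C(Br)\C(OC)=C(\Br)C=O)[P+](c2ccccc2)(c2ccccc2)c2ccccc2)c1.F[B-](F)(F)F | intermediate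
14 | methyl 3-(3,5-dibromo-4-methoxybenzyl)-4-methoxybenzoate | COC(=O)c1ccc(OC)c(Cc2cc(Br)c(OC)c(Br)c2)c1 | intermediate
15 | methyl 3-(3,5-dibromo-4-hydroxybenzyl)-4-hydroxybenzoate | COC(=O)c1ccc(O)c(Cc2cc(Br)c(O)c(Br)c2)c1 | intermediate
16 | methyl 3-bromo-5-(3,5-dibromo-4-hydroxybenzyl)-4-hydroxybenzoate | COC(=O)c1cc(Br)c(O)c(Cc2cc(Br)c(O)c(Br)c2)c1 | intermediate
17 | thelephenol, 2,6-dibromo-4-{[3-bromo-2-hydroxy-5-(hydroxymethyl)phenyl]methyl}phenol | OCc1cc(Br)c(O)c(Cc2cc(Br)c(O)c(Br)c2)c1 | target

**Count and risks**

Total step count: 10 steps.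
Longest linear sequence: 8 steps (steps 1, 2, 3, 4, 7, 8, 9, 10); steps 5 and 6 form the short branch to the pyrylium salt.

Steps most likely to fail:

1. Step 7 (the proposed new method). The ylide may attack C4 with displacement of methoxide, or transfer an electron to the cation, leading to dimerisation. The cation may also be O-demethylated by bromide or ylide. Finally, the dienal may fail to reach the geometry needed for closure and be consumed by intermolecular olefination. The fallback uses only known reactions, sets out from 1 and comes back to the route at 16. Addition of 4-MeOC6H4MgBr to the aldehyde of 1 (THF, −78 °C, where the ester is left alone) should give racemic methyl 3-[hydroxy(4-methoxyphenyl)methyl]-4-methoxybenzoate F1. Ionic hydrogenation of this doubly benzylic alcohol (Et3SiH, CF3CO2H, CH2Cl2) should give methyl 4-methoxy-3-(4-methoxybenzyl)benzoate F2. BBr3 under the conditions of step 8 should give methyl 4-hydroxy-3-(4-hydroxybenzyl)benzoate F3. Br2 (3 equiv) in AcOH should then fill the three free positions ortho to the hydroxyl groups (two on ring B, one on ring A; both para positions are blocked) and give 16.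

2. Step 6. O-alkylation of the electron-poor carbonyl oxygen may stall, and the salt may hydrolyse back to 9 during isolation. The fallback changes how the cation is made and protected, not the ring construction; it sets out from 9 and comes back at 15. Compound 9 is O-silylated in the flask with iPr3SiOTf (1.0 equiv, CH2Cl2, 0 °C) to 3,5-dibromo-4-[(triisopropylsilyl)oxy]pyrylium trifluoromethanesulfonate F4, a mode of 4-pyranone activation that is known to direct carbon nucleophiles to C2. Ylide 11 and then base are added as in step 7. The reaction should pass through the 2H-pyran adduct {1-{3,5-dibromo-4-[(triisopropylsilyl)oxy]-2H-pyran-2-yl}-2-[2-methoxy-5-(methoxycarbonyl)phenyl]ethyl}triphenylphosphonium trifluoromethanesulfonate F5 and the ring-opened {(3E,5Z)-4,6-dibromo-1-[2-methoxy-5-(methoxycarbonyl)phenyl]-7-oxo-5-[(triisopropylsilyl)oxy]hepta-3,5-dien-2-yl}triphenylphosphonium trifluoromethanesulfonate F6. The expected product is methyl 3-{3,5-dibromo-4-[(triisopropylsilyl)oxy]benzyl}-4-methoxybenzoate F7. Bu4NF in THF should give methyl 3-(3,5-dibromo-4-hydroxybenzyl)-4-methoxybenzoate F8, and BBr3 as in step 8 should cleave the remaining ring A methyl ether to give 15.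

3. Step 9. Site selectivity may be lost through ipso attack para to the ring B hydroxyl, with cleavage of the diarylmethane bridge, or through over-bromination of the free bisphenol. The fallback moves the bromination ahead of the demethylation; it sets out from 14 and comes back at 16. Treatment of the bis(methyl ether) 14 with Br2 in AcOH at 50 °C should brominate only the ring A position ortho to methoxy and meta to the ester, because ring B is a deactivated 2,6-dibromoanisole with no free ortho or para position. This should give methyl 3-bromo-5-(3,5-dibromo-4-methoxybenzyl)-4-methoxybenzoate F9, and BBr3 as in step 8 should then give 16 directly, bypassing 15.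

**Further compounds**

F1 | step 7 | methyl 3-[hydroxy(4-methoxyphenyl)methyl]-4-methoxybenzoate (racemic) | COC(=O)c1ccc(OC)c(C(O)c2ccc(OC)cc2)c1
F2 | step 7 | methyl 4-methoxy-3-(4-methoxybenzyl)benzoate | COC(=O)c1ccc(OC)c(Cc2ccc(OC)cc2)c1
F3 | step 7 | methyl 4-hydroxy-3-(4-hydroxybenzyl)benzoate | COC(=O)c1ccc(O)c(Cc2ccc(O)cc2)c1
F4 | step 6 | 3,5-dibromo-4-[(triisopropylsilyl)oxy]pyrylium trifluoromethanesulfonate | CC(C)[Si](Oc1c(Br)c[o+]cc1Br)(C(C)C)C(C)C.[O-]S(=O)(=O)C(F)(F)F
F5 | step 6 | {1-{3,5-dibromo-4-[(triisopropylsilyl)oxy]-2H-pyran-2-yl}-2-[2-methoxy-5-(methoxycarbonyl)phenyl]ethyl}triphenylphosphonium trifluoromethanesulfonate (racemic mixture of diastereomers) | COC(=O)c1ccc(OC)c(CC(C2OC=C(Br)C(O[Si](C(C)C)(C(C)C)C(C)C)=C2Br)[P+](c2ccccc2)(c2ccccc2)c2ccccc2)c1.[O-]S(=O)(=O)C(F)(F)F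
F6 | step 6 | {(3E,5Z)-4,6-dibromo-1-[2-methoxy-5-(methoxycarbonyl)phenyl]-7-oxo-5-[(triisopropylsilyl)oxy]hepta-3,5-dien-2-yl}triphenylphosphonium trifluoromethanesulfonate (racemic) | COC(=O)c1ccc(OC)c(CC(/C=C(Br)\C(O[Si](C(C)C)(C(C)C)C(C)C)=C(\Br)C=O)[P+](c2ccccc2)(c2ccccc2)c2ccccc2)c1.[O-]S(=O)(=O)C(F)(F)F
F7 | step 6 | methyl 3-{3,5-dibromo-4-[(triisopropylsilyl)oxy]benzyl}-4-methoxybenzoate | COC(=O)c1ccc(OC)c(Cc2cc(Br)c(O[Si](C(C)C)(C(C)C)C(C)C)c(Br)c2)c1
F8 | step 6 | methyl 3-(3,5-dibromo-4-hydroxybenzyl)-4-methoxybenzoate | COC(=O)c1ccc(OC)c(Cc2cc(Br)c(O)c(Br)c2)c1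
F9 | step 9 | methyl 3-bromo-5-(3,5-dibromo-4-methoxybenzyl)-4-methoxybenzoate | COC(=O)c1cc(Br)c(OC)c(Cc2cc(Br)c(OC)c(Br)c2)c1
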